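**Plan**

1. Retrosynthesis: remove the silyl ether, then cut the two pyran bonds O1–C2 and C3–C4 of the chroman (o-quinone methide hetero-Diels–Alder, the presumed biosynthetic union). Next cut the ring bond from chroman C3 to the neighbouring ring CH2, and finally the two alkenes of the open chain, back to ring-opened (R)-α-terpineol.
2. Enabling feature: chroman C2(CH3)–C3(H) is the footprint of an (E)-C(CH3)=CH alkene in a ten-membered 1,5-diene. C3 is therefore a vinylic CH (vinyl iodide), and the CH2 beside it lies two carbons from the (Z)-C(CH3)=CH alkene, so it is the end carbon of a 1,3-diene that 9-BBN converts into a primary borane.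
3. Forward: open chain (steps 1–6), ten-membered carbocycle (step 7), arene made separately (steps 8–10), pyran ring fused on by cycloaddition (step 11), desilylation (step 12).
4. Stereochemistry: the carbinol-bearing ring carbon is bought with (R)-α-terpineol. The Z and E alkene geometries come from the iodo-ylide olefination and the carboalumination. The three chroman stereocentres arise together in step 11 by substrate control.

Key step: step 7

Assumption: the ring alkene is taken as drawn, (Z) with both ring CH2 groups on the same side, and (R)-(+)-α-terpineol of high enantiomeric purity is used as the chiral-pool material.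

**Route**

Step 1
Reactants: 1 (R)-(+)-α-terpineol
Product: 2 triethyl({2-[(1R)-4-methylcyclohex-3-en-1-yl]propan-2-yl}oxy)silane
Conditions: TESOTf, 2,6-lutidine, CH2Cl2, −78 → 0 °C
Reagents that add atoms: triethylsilyl trifluoromethanesulfonate CC[Si](CC)(CC)OS(=O)(=O)C(F)(F)F
Why: Silylation of a hindered tertiary alcohol with a silyl triflate and a non-nucleophilic base is standard, and the ether keeps the carbinol from forming a lactol with the aldehyde made next and from consuming the amide bases, AlMe3 and 9-BBN used later.

Step 2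
Reactants: 2 triethylsilyl ether of α-terpineol
Product: 4 (3R)-6-oxo-3-[2-(triethylsilyloxy)propan-2-yl]heptanal, via secondary ozonide 3 (not isolated)
Conditions: O3, CH2Cl2, −78 °C; then PPh3, −78 °C → rt
Reagents that add atoms: ozone [O-][O+]=O
Why: Criegee ozonolysis of the only alkene with reductive work-up should give the open keto-aldehyde, the stereocentre being untouched.

Step 3
Reactants: 4 keto-aldehyde
Product: 5 (5R,7Z)-8-iodo-5-[2-(triethylsilyloxy)propan-2-yl]non-7-en-2-one
Conditions: EtPPh3I, n-BuLi, THF, 0 °C → rt; I2, −78 °C; NaN(SiMe3)2, −78 → −20 °C; then 4, −78 °C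
Reagents that add atoms: ethyltriphenylphosphonium iodide CC[P+](c1ccccc1)(c1ccccc1)c1ccccc1.[I-]; iodine II
Why: Stork–Zhao-type Wittig olefination with the α-iodo ylide at −78 °C should take the aldehyde in preference to the much less electrophilic methyl ketone and, as a non-stabilised ylide, give the (Z)-2-iodoalkene with iodine cis to the chain.

Step 4
Reactants: 5 (Z)-vinyl iodide
Product: 6 (5R,7Z)-8-methyl-5-[2-(triethylsilyloxy)propan-2-yl]deca-7,9-dien-2-one
Conditions: tributyl(vinyl)stannane, Pd(PPh3)4 (cat.), CuI (cat.), CsF, DMF, 45 °C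
Reagents that add atoms: tributyl(vinyl)stannane C=C[Sn](CCCC)(CCCC)CCCC
Why: Stille coupling of a vinyl iodide proceeds with retention of alkene geometry and tolerates the ketone, so the (Z)-configured 2-substituted 1,3-diene should result.

Step 5
Reactants: 6 dienyl methyl ketone
Product: 10 (3Z,6R)-3-methyl-6-[2-(triethylsilyloxy)propan-2-yl]deca-1,3-dien-9-yne, via lithium enolate 7 (not isolated), via enol phosphate 8 (not isolated), via lithium acetylide 9 (not isolated)
Conditions: LiN(iPr)2 (1.1 equiv), THF, −78 °C; ClP(O)(OEt)2, −78 °C → rt; LiN(iPr)2 (2.3 equiv), −78 °C → rt; then H2O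
Reagents that add atoms: none
Why: Negishi alkyne synthesis from a methyl ketone (kinetic deprotonation at CH3, O-phosphorylation, base-induced elimination of diethyl phosphate) should leave the silyl ether and the diene alone at these temperatures.

Step 6
Reactants: 10 terminal alkyne
Product: 12 (1E,5R,7Z)-1-iodo-2,8-dimethyl-5-[2-(triethylsilyloxy)propan-2-yl]deca-1,7,9-triene, via alkenyl dimethylalane 11 (not isolated)
Conditions: AlMe3, Cp2ZrCl2 (cat.), CH2Cl2, 0 °C → rt; then I2, THF, −30 °C
Reagents that add atoms: trimethylaluminium C[Al](C)C; iodine II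
Why: Negishi zirconium-catalysed carboalumination adds CH3 and Al syn across the terminal alkyne with Al on the end carbon, and iodinolysis with retention gives the (E)-2-methyl-1-iodoalkene; alkenes are carbometallated far more slowly, so the diene should survive.

Step 7
Reactants: 12 (E)-vinyl iodide carrying the (Z)-1,3-diene
Product: 14 triethyl({2-[(1R,3Z,7E)-4,8-dimethylcyclodeca-3,7-dien-1-yl]propan-2-yl}oxy)silane, via B-alkyl-9-BBN borane 13 (not isolated)
Conditions: 9-BBN, THF, 0 °C → rt; then slow addition (syringe pump) to Pd(dppf)Cl2 (cat.), AsPh3, Cs2CO3, DMF/THF/H2O, 45 °C, about 2 mM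
Reagents that add atoms: none
Why: 9-BBN adds B–H only to the monosubstituted terminus of the diene to give the primary homoallylic borane 13; zerovalent palladium then inserts into the vinylic C–I bond with retention, the base-activated borate transfers its primary alkyl group to palladium, and reductive elimination from the eleven-membered palladacycle forms the bond between the vinylic CH (the future chroman C3) and the CH2 beside it. The closest known reaction type is the intramolecular B-alkyl Suzuki–Miyaura macrocyclisation of an ω-boryl alkenyl iodide. One ring closes, the ten-membered carbocycle, by an sp2–sp3 coupling that leaves both trisubstituted alkenes endocyclic. No stereocentre is created: the E geometry of the new ring alkene is carried over from step 6, the Z geometry from step 3, and the single (R) stereocentre is remote and unaffected. The step needs hydroboration at the terminal vinyl carbon only (secured by the bulk of 9-BBN and the inertness of the iodo-substituted and trisubstituted alkenes), ring closure instead of oligomerisation (slow addition at high dilution, helped by the cis alkene that turns the chain ends toward each other), and coupling instead of β-hydride elimination (wide bite angle of dppf together with AsPh3); the temperature is kept low so that the (E,Z)-1,5-diene does not undergo Cope rearrangement.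

Step 8
Reactants: 15 phloroglucinol
Product: 16 3-methyl-1-(2,4,6-trihydroxyphenyl)butan-1-one
Conditions: isovaleryl chloride, AlCl3, PhNO2, rt → 60 °C
Reagents that add atoms: 3-methylbutanoyl chloride CC(C)CC(Cl)=O
Why: Friedel–Crafts C-acylation of phloroglucinol should stop at the mono-ketone because the acyl group deactivates the ring.

Step 9
Reactants: 16 acylphloroglucinol
Product: 17 2-(3-methylbutyl)benzene-1,3,5-triol
Conditions: Et3SiH, CF3CO2H, rt
Reagents that add atoms: none
Why: Ionic hydrogenation should work because the protonated aryl ketone and then the derived benzylic cation, both stabilised by the ortho and para hydroxyl groups, each accept hydride from the silane.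

Step 10
Reactants: 17 isopentylphloroglucinol
Product: 19 2,4,6-trihydroxy-5-(3-methylbutyl)benzene-1,3-dicarbaldehyde, via bis(iminium) salt 18 (not isolated)
Conditions: POCl3, DMF, EtOAc, 0 °C → rt; then H2O, 50 °C
Reagents that add atoms: N,N-dimethylformamide CN(C)C=O; water O
Why: Vilsmeier–Haack formylation should take both free positions of the electron-rich triol, and hydrolysis of the bis(iminium) salt releases the dialdehyde.

Step 11
Reactants: 14 ten-membered (E,Z)-diene; 19 isopentyl diformylphloroglucinol
Product: 21 O-triethylsilyl ether of the target (trans-fused chroman, C2 R, C3 S, C4 S, silyloxypropyl-bearing ring carbon R, ring alkene Z), via o-quinone methide 20 (not isolated)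
Conditions: DDQ (slow addition), MeNO2, 0 °C → rt
Reagents that add atoms: none
Why: DDQ dehydrogenates the benzylic CH2 of 19 to o-quinone methide 20, which should add as an electron-poor heterodiene (inverse-demand hetero-Diels–Alder) to the strained (E)-alkene of 14 faster than to the (Z)-alkene, oxygen going to the methyl-bearing carbon; suprafacial addition gives the trans ring fusion (C2, C3), the transition state with the vinylic H under the heterodiene places isobutyl trans to the ring CH2 on C3 (C4), and attack on the outer face of the ring conformer with the silyloxypropyl group pseudo-equatorial relates all three centres to the terpineol-derived one.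

Step 12
Reactants: 21 silyl ether of the target
Product: 22 target CNP0570248.1
Conditions: HF·pyridine, pyridine, THF, 0 °C → rt
Reagents that add atoms: none
Why: Fluoride cleavage of the tertiary triethylsilyl ether under buffered conditions should leave the phenolic aldehydes, the chroman and the (Z)-alkene untouched.

**Compound list**

1 | (R)-(+)-α-terpineol, 2-[(1R)-4-methylcyclohex-3-en-1-yl]propan-2-ol | CC1=CC[C@H](C(C)(C)O)CC1 | starting material
2 | triethyl({2-[(1R)-4-methylcyclohex-3-en-1-yl]propan-2-yl}oxy)silane | CC1=CC[C@H](C(C)(C)O[Si](CC)(CC)CC)CC1 | intermediate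
3 | secondary ozonide of 2 (1-methyl-7,8,9-trioxabicyclo[4.2.1]nonane with the silyloxypropyl group on C4) | CC12OOC(O1)C[C@H](C(C)(C)O[Si](CC)(CC)CC)CC2 | intermediate (not isolated)
4 | (3R)-6-oxo-3-[2-(triethylsilyloxy)propan-2-yl]heptanal | O=CC[C@H](C(C)(C)O[Si](CC)(CC)CC)CCC(C)=O | intermediate
5 | (5R,7Z)-8-iodo-5-[2-(triethylsilyloxy)propan-2-yl]non-7-en-2-one | C/C(I)=C/C[C@H](C(C)(C)O[Si](CC)(CC)CC)CCC(C)=O | intermediate
6 | (5R,7Z)-8-methyl-5-[2-(triethylsilyloxy)propan-2-yl]deca-7,9-dien-2-one | C/C(C=C)=C/C[C@H](C(C)(C)O[Si](CC)(CC)CC)CCC(C)=O | intermediate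
7 | terminal lithium enolate of 6 | C/C(C=C)=C/C[C@H](C(C)(C)O[Si](CC)(CC)CC)CCC(=C)O[Li] | intermediate (not isolated)
8 | diethyl (5R,7Z)-8-methyl-5-[2-(triethylsilyloxy)propan-2-yl]deca-1,7,9-trien-2-yl phosphate | C/C(C=C)=C/C[C@H](C(C)(C)O[Si](CC)(CC)CC)CCC(=C)OP(=O)(OCC)OCC | intermediate (not isolated)
9 | lithium acetylide of 10 | C/C(C=C)=C/C[C@H](C(C)(C)O[Si](CC)(CC)CC)CCC#C[Li] | intermediate (not isolated)
10 | (3Z,6R)-3-methyl-6-[2-(triethylsilyloxy)propan-2-yl]deca-1,3-dien-9-yne | C/C(C=C)=C/C[C@H](C(C)(C)O[Si](CC)(CC)CC)CCC#C | intermediate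
11 | (E)-alkenyl dimethylalane from 10 (Al on the terminal carbon, cis to the new methyl) | C/C(C=C)=C/C[C@H](C(C)(C)O[Si](CC)(CC)CC)CC/C(C)=C/[Al](C)C | intermediate (not isolated)
12 | (1E,5R,7Z)-1-iodo-2,8-dimethyl-5-[2-(triethylsilyloxy)propan-2-yl]deca-1,7,9-triene | C/C(C=C)=C/C[C@H](C(C)(C)O[Si](CC)(CC)CC)CC/C(C)=C/I | intermediate
13 | 9-{(3Z,6R,9E)-10-iodo-3,9-dimethyl-6-[2-(triethylsilyloxy)propan-2-yl]deca-3,9-dien-1-yl}-9-borabicyclo[3.3.1]nonane | C/C(CCB1C2CCCC1CCC2)=C/C[C@H](C(C)(C)O[Si](CC)(CC)CC)CC/C(C)=C/I | intermediate (not isolated)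
14 | triethyl({2-[(1R,3Z,7E)-4,8-dimethylcyclodeca-3,7-dien-1-yl]propan-2-yl}oxy)silane | C/C1=C/C[C@H](C(C)(C)O[Si](CC)(CC)CC)CC/C(C)=C/CC1 | intermediate
15 | phloroglucinol (benzene-1,3,5-triol) | Oc1cc(O)cc(O)c1 | starting material
16 | 3-methyl-1-(2,4,6-trihydroxyphenyl)butan-1-one | CC(C)CC(=O)c1c(O)cc(O)cc1O | intermediate
17 | 2-(3-methylbutyl)benzene-1,3,5-triol | CC(C)CCc1c(O)cc(O)cc1O | intermediate
18 | bis(N,N-dimethyliminium) dichloride of 19 | CC(C)CCc1c(O)c(C=[N+](C)C)c(O)c(C=[N+](C)C)c1O.[Cl-].[Cl-] | intermediate (not isolated)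
19 | 2,4,6-trihydroxy-5-(3-methylbutyl)benzene-1,3-dicarbaldehyde | CC(C)CCc1c(O)c(C=O)c(O)c(C=O)c1O | intermediate
20 | o-quinone methide, 2,4-dihydroxy-5-(3-methylbutylidene)-6-oxocyclohexa-1,3-diene-1,3-dicarbaldehyde | CC(C)CC=C1C(=O)C(C=O)=C(O)C(C=O)=C1O | intermediate (not isolated)
21 | O-triethylsilyl ether of the target: 6,8-diformyl-5,7-dihydroxy-4-isobutyl-2-methylchroman (2R,3S,4S) whose C3 and C2 are bridged trans by CH2CH2–C(CH3)=CH–CH2–CH[C(CH3)2OSiEt3]–CH2CH2 (from C3 to C2), alkene Z, side-chain-bearing carbon R | C/C1=C/C[C@H](C(C)(C)O[Si](CC)(CC)CC)CC[C@@]2(C)Oc3c(C=O)c(O)c(C=O)c(O)c3[C@@H](CC(C)C)[C@@H]2CC1 | intermediate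
22 | CNP0570248.1: as 21 with a free tertiary alcohol, C(CH3)2OH | C/C1=C/C[C@H](C(C)(C)O)CC[C@@]2(C)Oc3c(C=O)c(O)c(C=O)c(O)c3[C@@H](CC(C)C)[C@@H]2CC1 | target

**Count and risks**

Total step count: 12. Longest linear sequence: 9 steps (steps 1–7, 11 and 12, from compound 1).

Steps most likely to fail:

Step 7. Intermolecular coupling (oligomerisation), protodeboronation or β-hydride elimination may outrun closure of the strained ten-membered ring. Fallback, from 12 back to 14, with a preformed organozinc in place of the borate: borane 13, made from 12 as in step 7, is oxidised with NaBO3·4H2O to the homoallylic alcohol (3Z,6R,9E)-10-iodo-3,9-dimethyl-6-[2-(triethylsilyloxy)propan-2-yl]deca-3,9-dien-1-ol F1. I2, PPh3 and imidazole convert it into the primary iodide (1E,5R,7Z)-1,10-diiodo-2,8-dimethyl-5-[2-(triethylsilyloxy)propan-2-yl]deca-1,7-diene F2. Zn dust with LiCl in THF inserts into the alkyl C–I bond only, giving the alkylzinc iodide F3 (not isolated). F3 is added slowly to Pd2(dba)3 and SPhos in THF/NMP for an intramolecular Negishi coupling that returns to the route at 14.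

Step 11. DDQ may abstract hydride from the allylic positions of the strained diene, the acidic hydroquinone may trigger transannular cyclisation before the o-quinone methide is captured, and facial discrimination by the macrocycle may be low. Fallback, from 15 and 14 back to 21, generating the same o-quinone methide 20 without oxidant and with reagent control: phloroglucinol 15 is formylated twice (POCl3, DMF, then water) through the bis(iminium) salt F4 (not isolated) to 2,4-diformylphloroglucinol F5. F5, isovaleraldehyde and 14 are combined with ethylenediammonium diacetate in MeCN/CH2Cl2 at rt (domino Knoevenagel–hetero-Diels–Alder). If the facial bias needs reinforcement, a chiral BINOL-derived phosphoric acid (TRIP) is added so that 20 reacts as a hydrogen-bonded chiral complex. The sequence returns at 21.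

Step 3. Z-selectivity may erode, and the basic iodo-ylide may enolise or attack the methyl ketone. Fallback, from 4 back to 6, bypassing 5 and step 4: Still–Gennari olefination of 4 with ethyl 2-[bis(2,2,2-trifluoroethoxy)phosphoryl]propanoate, KN(SiMe3)2 and 18-crown-6 in THF at −78 °C gives the (Z)-enoate ethyl (2Z,5R)-2-methyl-8-oxo-5-[2-(triethylsilyloxy)propan-2-yl]non-2-enoate F6 with the ketone untouched. i-Bu2AlH reduces ester and ketone to the diol (2Z,5R)-2-methyl-5-[2-(triethylsilyloxy)propan-2-yl]non-2-ene-1,8-diol F7. Dess–Martin periodinane buffered with NaHCO3 gives the keto-enal (2Z,5R)-2-methyl-8-oxo-5-[2-(triethylsilyloxy)propan-2-yl]non-2-enal F8. Methylenetriphenylphosphorane (1 equiv, −78 °C) then methylenates the aldehyde selectively to give diene 6.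

Further compounds

F1 | step 7 | (3Z,6R,9E)-10-iodo-3,9-dimethyl-6-[2-(triethylsilyloxy)propan-2-yl]deca-3,9-dien-1-ol | C/C(CCO)=C/C[C@H](C(C)(C)O[Si](CC)(CC)CC)CC/C(C)=C/I
F2 | step 7 | (1E,5R,7Z)-1,10-diiodo-2,8-dimethyl-5-[2-(triethylsilyloxy)propan-2-yl]deca-1,7-diene | C/C(CCI)=C/C[C@H](C(C)(C)O[Si](CC)(CC)CC)CC/C(C)=C/I
F3 | step 7 | alkylzinc iodide from F2 (not isolated) | C/C(CC[Zn]I)=C/C[C@H](C(C)(C)O[Si](CC)(CC)CC)CC/C(C)=C/I
F4 | step 11 | bis(N,N-dimethyliminium) dichloride of F5 (not isolated) | C[N+](C)=Cc1c(O)cc(O)c(C=[N+](C)C)c1O.[Cl-].[Cl-]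
F5 | step 11 | 2,4-diformylphloroglucinol (2,4,6-trihydroxybenzene-1,3-dicarbaldehyde) | O=Cc1c(O)cc(O)c(C=O)c1O
F6 | step 3 | ethyl (2Z,5R)-2-methyl-8-oxo-5-[2-(triethylsilyloxy)propan-2-yl]non-2-enoate | C/C(C(=O)OCC)=C/C[C@H](C(C)(C)O[Si](CC)(CC)CC)CCC(C)=O
F7 | step 3 | (2Z,5R)-2-methyl-5-[2-(triethylsilyloxy)propan-2-yl]non-2-ene-1,8-diol (mixture at C8) | C/C(CO)=C/C[C@H](C(C)(C)O[Si](CC)(CC)CC)CCC(C)O
F8 | step 3 | (2Z,5R)-2-methyl-8-oxo-5-[2-(triethylsilyloxy)propan-2-yl]non-2-enal | C/C(C=O)=C/C[C@H](C(C)(C)O[Si](CC)(CC)CC)CCC(C)=O
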